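**Retrosynthetic overview**

1. The butenolide is made last, by syn-carbocupration and lactonisation of a γ-hydroxy ynoate whose C16 carbinol comes from a catalytic asymmetric alkynylation. The 13Z olefin comes from a Wittig reaction of an α-alkoxy C13 ketone, and the chain is joined to C9 by B-alkyl Suzuki–Miyaura coupling of a C8=C9 enol triflate.
2. The enol triflate comes from a bicyclic C8=C9 silyl enol ether that carries a temporary formyl group on C6, removed by decarbonylation.
3. Rings A and B are closed in one operation from an achiral open-chain silyloxytriene enal: bond C5–C10 first (ring A), then C6–C7 (ring B). The lactone ring is closed last.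
4. Enabling feature: ring B is a cyclohexene whose C8=C9 double bond flanks the quaternary ring-fusion carbon C10. C9 can therefore be a masked ketone, C10 its nucleophilic α-carbon and C5 (with a removable formyl on C6) a β-acceptor carbon, so ring B is the [4+2] sum of a 2-silyloxydiene C7=C8–C9=C10 and a C5=C6 enal linked through C1–C4 of ring A.
5. The open chain is built from isobutyronitrile, 1,3-dibromopropane and methyl 2-methyl-3-oxopentanoate.

Key step: step 9

Remark: labdane-type locants are used (decalin C1–C10 with the geminal methyls on C4, ring fusion C5/C10, ring alkene C8=C9; chain C11–C16, C16 being the lactone carbinol carbon). The target is read from its SMILES as 5S,10S,16R with a 13Z olefin. "Dec" in names stands for (4aS,8aS)-2,5,5,8a-tetramethyl-3,4,4a,5,6,7,8,8a-octahydronaphthalen-1-yl.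

**Route**

Step 1
Reactants: 1 isobutyronitrile; 2 1,3-dibromopropane
Product: 4 5-bromo-2,2-dimethylpentanenitrile, via lithiated isobutyronitrile 3 (not isolated)
Conditions: LiN(i-Pr)2, THF, −78 °C; then 2 (3 equiv), −78 °C → rt
Reagents that add atoms: none
Why: SN2 alkylation of the α-lithiated nitrile should give the quaternary carbon C4, the excess of dibromide suppressing double alkylation; no stereocentre is formed.

Step 2
Reactants: 5 methyl 2-methyl-3-oxopentanoate; 4 5-bromo-2,2-dimethylpentanenitrile
Product: 7 methyl 2-(4-cyano-4-methylpentyl)-2-methyl-3-oxopentanoate (racemic), via sodium enolate 6 (not isolated)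
Conditions: NaH, DMF, 0 °C; then 4, NaI (cat.), 60 °C
Reagents that add atoms: none
Why: Acetoacetic-ester-type C-alkylation of the stabilised enolate by the primary bromide (in-situ Finkelstein exchange) should join C1 to C10; the new stereocentre is racemic and without consequence.

Step 3
Reactants: 7 methyl 2-(4-cyano-4-methylpentyl)-2-methyl-3-oxopentanoate
Product: 8 2,2,6-trimethyl-7-oxononanenitrile (racemic)
Conditions: LiCl, H2O, DMSO, 150 °C
Reagents that add atoms: none
Why: Krapcho demethoxycarbonylation under neutral conditions should leave the nitrile and ketone untouched; the C10 stereocentre is racemic and later becomes sp2.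

Step 4
Reactants: 8 2,2,6-trimethyl-7-oxononanenitrile
Product: 12 2,2,6,8-tetramethyl-7-oxonon-8-enenitrile (racemic), via lithium enolate 9 (not isolated), via Mannich base 10 (not isolated), via trimethylammonium iodide 11 (not isolated)
Conditions: LiN(i-Pr)2, THF, −78 °C; CH2=NMe2+ I−, −78 °C → rt; then MeI, CH2Cl2, rt; then DBU, rt
Reagents that add atoms: N,N-dimethylmethyleneiminium iodide C=[N+](C)C.[I-]
Why: Kinetic deprotonation on the less hindered ethyl side, Mannich reaction, N-quaternisation and base-induced elimination should give the isopropenyl ketone (α-methylenation), which supplies C7 and C8.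

Step 5
Reactants: 12 2,2,6,8-tetramethyl-7-oxonon-8-enenitrile
Product: 13 2,2,6,8-tetramethyl-7-[(triisopropylsilyl)oxy]nona-6,8-dienenitrile (mixture of C6=C7 isomers)
Conditions: TIPSOTf, Et3N, CH2Cl2, 0 °C → rt
Reagents that add atoms: triisopropylsilyl trifluoromethanesulfonate CC(C)[Si](C(C)C)(C(C)C)OS(=O)(=O)C(F)(F)F
Why: Soft enolisation can only occur at the single α'-hydrogen (on C10) and should give the 2-silyloxydiene; both enol ether isomers are carried on because the geometry is erased in step 9.

Step 6
Reactants: 13 2,2,6,8-tetramethyl-7-[(triisopropylsilyl)oxy]nona-6,8-dienenitrile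
Product: 15 2,2,6,8-tetramethyl-7-[(triisopropylsilyl)oxy]nona-6,8-dienal, via N-aluminio aldimine 14 (not isolated)
Conditions: i-Bu2AlH, CH2Cl2, −78 °C; then aq. potassium sodium tartrate, 0 °C
Reagents that add atoms: water O
Why: Partial reduction of the nitrile should stop at the N-metalated aldimine, which the neutral aqueous work-up hydrolyses to the neopentyl aldehyde (C5) without cleaving the bulky silyl enol ether.

Step 7
Reactants: 15 2,2,6,8-tetramethyl-7-[(triisopropylsilyl)oxy]nona-6,8-dienal; 16 diethyl {2-[methoxy(methyl)amino]-2-oxoethyl}phosphonate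
Product: 18 (2E)-N-methoxy-N,4,4,8,10-pentamethyl-9-[(triisopropylsilyl)oxy]undeca-2,8,10-trienamide, via sodium phosphonate 17 (not isolated)
Conditions: 16, NaH, THF, 0 °C; then 15, 0 °C → rt
Reagents that add atoms: none
Why: Horner–Wadsworth–Emmons olefination of the non-enolisable aldehyde should give the E-configured C5=C6 unsaturated N-methoxy-N-methylamide, an acceptor too weak to react with the silyl enol ether.

Step 8
Reactants: 18 (2E)-N-methoxy-N,4,4,8,10-pentamethyl-9-[(triisopropylsilyl)oxy]undeca-2,8,10-trienamide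
Product: 20 (2E)-4,4,8,10-tetramethyl-9-[(triisopropylsilyl)oxy]undeca-2,8,10-trienal (its C3 is labdane C5, its C8 is labdane C10), via aluminium hemiaminal 19 (not isolated)
Conditions: i-Bu2AlH, THF, −78 °C; then aq. potassium sodium tartrate, 0 °C
Reagents that add atoms: none
Why: Reduction of the N-methoxy-N-methylamide should stop at the chelated tetrahedral intermediate and release the E-enal only on cold neutral work-up, so that enal and silyl enol ether first meet without any acid present.

Step 9
Reactants: 20 (2E)-4,4,8,10-tetramethyl-9-[(triisopropylsilyl)oxy]undeca-2,8,10-trienal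
Product: 23 (1S,4aS,8aS)-3,4a,8,8-tetramethyl-4-[(triisopropylsilyl)oxy]-1,2,4a,5,6,7,8,8a-octahydronaphthalene-1-carbaldehyde (trans-fused; formyl on labdane C6), via iminium ion 21 (not isolated), via enamine oxocarbenium 22 (not isolated)
Conditions: (2S,5S)-5-benzyl-2-tert-butyl-3-methylimidazolidin-4-one (20 mol %), 2,4-dinitrobenzoic acid (20 mol %), H2O (2 equiv), CH2Cl2, −40 → −10 °C
Reagents that add atoms: none
Why: Proposed new method: the imidazolidinone condenses with the enal to the E-iminium ion 21, C10 of the tethered silyl enol ether adds to C5 (6-exo-trig Mukaiyama–Michael addition that forms the C5–C10 bond and closes ring A) to give 22, whose enamine carbon C6 then adds to C7 of the O-silylated isopropenyl ketone (6-endo-trig Michael addition that closes ring B), and hydrolysis of the product iminium ion releases 23 and the catalyst, overall a stepwise [4+2] of a 2-silyloxydiene with an enal. The closest known reaction types are the imidazolidinone-catalysed intramolecular Diels–Alder reaction of 1,7,9-decatrienals, the iminium-catalysed Mukaiyama–Michael addition of silyl enol ethers and iminium–enamine cascades; new is their combination on a tetrasubstituted silyl enol ether that must forge a quaternary carbon next to a neopentyl centre. C5 is set by the catalyst, whose benzyl group covers one face of the E-iminium ion so that C10 should add to the Si face of C5 (C4 > C6 > H), the sense this catalyst shows with β-alkyl enals. C10 is set relative to C5 by a chair-like transition state of the forming ring A in which the C9 enol ether unit and the C6 iminium unit are both pseudo-equatorial and the C10 methyl is axial (the alternative pushes the C9 unit against the axial C4 methyl), which should give the trans ring fusion, while C6 (equatorial formyl expected) is erased in step 10. Because the first bond is made by a polar addition and not by a synchronous cycloaddition, both geometrical isomers of the C9=C10 enol ether can converge on the same C10 configuration and the twisted diene need not become planar. The step needs C10 rather than C7 as the nucleophilic terminus, which the 2-silyloxy group secures, 1,4- over 1,2-addition, which iminium activation and the six-membered closure secure, and survival of the silyl enol ethers, for which the bulky silyl group and the weak acid co-catalyst are chosen.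

Step 10
Reactants: 23 (1S,4aS,8aS)-3,4a,8,8-tetramethyl-4-[(triisopropylsilyl)oxy]-1,2,4a,5,6,7,8,8a-octahydronaphthalene-1-carbaldehyde
Product: 24 triisopropyl(Dec-oxy)silane
Conditions: RhCl(PPh3)3 (1.05 equiv), PhMe, 110 °C
Reagents that add atoms: none
Why: Stoichiometric Tsuji–Wilkinson decarbonylation should excise the activating formyl group and leave C6 as CH2; C5 and C10 are not touched.

Step 11
Reactants: 24 triisopropyl(Dec-oxy)silane
Product: 25 Dec trifluoromethanesulfonate
Conditions: CsF, PhNTf2, DME, rt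
Reagents that add atoms: N-phenylbis(trifluoromethanesulfonimide) O=S(=O)(N(c1ccccc1)S(=O)(=O)C(F)(F)F)C(F)(F)F
Why: Fluoride-induced cleavage of the silyl enol ether should release the regiodefined C8=C9 enolate, which is O-triflated in situ, so the tetrasubstituted olefin is fixed in its final position.

Step 12
Reactants: 26 but-3-ene-1,2-diol (racemic)
Product: 27 1-(methoxymethoxy)but-3-en-2-ol (racemic)
Conditions: MOMCl (1 equiv), i-Pr2NEt, CH2Cl2, −40 → 0 °C
Reagents that add atoms: chloromethyl methyl ether COCCl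
Why: Alkylation should favour the less hindered primary hydroxyl (the minor secondary ether and bis-ether would be removed by chromatography); the carbinol centre is later oxidised.

Step 13
Reactants: 25 Dec trifluoromethanesulfonate; 27 1-(methoxymethoxy)but-3-en-2-ol
Product: 29 1-(methoxymethoxy)-4-Dec-butan-2-ol (mixture of carbinol epimers), via alkylborane 28 (not isolated)
Conditions: 27, 9-BBN-H (2.2 equiv), THF, 0 °C → rt; then 25, PdCl2(dppf) (10 mol %), AsPh3, Cs2CO3, DMF–H2O, 60 °C
Reagents that add atoms: none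
Why: Anti-Markovnikov hydroboration followed by B-alkyl Suzuki–Miyaura coupling with the enol triflate should forge C9–C11 with the ring olefin unchanged.

Step 14
Reactants: 29 1-(methoxymethoxy)-4-Dec-butan-2-ol
Product: 30 1-(methoxymethoxy)-4-Dec-butan-2-one
Conditions: Dess–Martin periodinane, NaHCO3, CH2Cl2, rt
Reagents that add atoms: none
Why: Buffered Dess–Martin oxidation should give the α-alkoxy C13 ketone without touching the electron-rich ring olefin.

Step 15
Reactants: 30 1-(methoxymethoxy)-4-Dec-butan-2-one; 31 [2-(1,3-dioxolan-2-yl)ethyl]triphenylphosphonium bromide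
Product: 33 2-{(2Z)-3-[(methoxymethoxy)methyl]-5-Dec-pent-2-en-1-yl}-1,3-dioxolane, via ylide 32 (not isolated)
Conditions: 31, KN(SiMe3)2, THF, −78 → 0 °C; then 30, −78 °C → rt
Reagents that add atoms: none
Why: The Wittig reaction of a non-stabilised ylide with an α-alkoxy ketone is known to place the alkoxymethyl group cis to the ylide-derived chain, which should set the 13Z trisubstituted olefin.

Step 16
Reactants: 33 2-{(2Z)-3-[(methoxymethoxy)methyl]-5-Dec-pent-2-en-1-yl}-1,3-dioxolane
Product: 34 (3Z)-4-[(methoxymethoxy)methyl]-6-Dec-hex-3-enal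
Conditions: PPTS, acetone–H2O (9:1), 55 °C
Reagents that add atoms: water O
Why: Mild acetal hydrolysis should free the C16 aldehyde while the methoxymethyl ether survives and the weak acid does not move the β,γ-double bond into conjugation.

Step 17
Reactants: 34 (3Z)-4-[(methoxymethoxy)methyl]-6-Dec-hex-3-enal; 35 methyl propiolate
Product: 37 methyl (4R,6Z)-4-hydroxy-7-[(methoxymethoxy)methyl]-9-Dec-non-6-en-2-ynoate, via zinc acetylide 36 (not isolated)
Conditions: 35, Me2Zn, (S,S)-ProPhenol [2,6-bis{[(S)-2-(hydroxydiphenylmethyl)pyrrolidin-1-yl]methyl}-4-methylphenol] (20 mol %), Ph3PO (40 mol %), PhMe, 0 °C; then 34 (slow addition), 0 → 4 °C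
Reagents that add atoms: none
Why: Zinc–ProPhenol-catalysed asymmetric alkynylation should set C16 as R by delivery of the alkynylzinc to the Si face of the aldehyde (O > C15 > H); the (S,S)-ligand is expected to give this sense and the assignment would be confirmed by Mosher ester analysis before proceeding.

Step 18
Reactants: 37 methyl (4R,6Z)-4-hydroxy-7-[(methoxymethoxy)methyl]-9-Dec-non-6-en-2-ynoate; 38 tributyl[(methoxymethoxy)methyl]stannane
Product: 42 (5R)-4-[(methoxymethoxy)methyl]-5-{(2Z)-3-[(methoxymethoxy)methyl]-5-Dec-pent-2-en-1-yl}furan-2(5H)-one, via organolithium 39 (not isolated), via cuprate 40 (not isolated), via hydroxy enoate 41 (not isolated)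
Conditions: 38, n-BuLi, THF, −78 °C; CuBr·SMe2, −78 → −40 °C; then 37, −78 → −20 °C; aq. NH4Cl–NH3
Reagents that add atoms: none
Why: Syn-carbocupration of the ynoate by the alkoxymethyl cuprate (conjugate addition) places the C16 oxygen cis to the ester, so the adduct should lactonise to the β-substituted butenolide with C16 untouched.

Step 19
Reactants: 42 (5R)-4-[(methoxymethoxy)methyl]-5-{(2Z)-3-[(methoxymethoxy)methyl]-5-Dec-pent-2-en-1-yl}furan-2(5H)-one
Product: 43 16-epi-luffarin L, (5R)-4-(hydroxymethyl)-5-{(2Z)-3-(hydroxymethyl)-5-Dec-pent-2-en-1-yl}furan-2(5H)-one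
Conditions: Me2BBr, CH2Cl2, −78 °C; then THF–aq. NaHCO3
Reagents that add atoms: none
Why: Low-temperature cleavage of both methoxymethyl ethers by the bromoborane (acetal exchange, then hydrolysis) should free the two primary alcohols without disturbing the butenolide, the olefins or C16.

**Compound list**

1 | isobutyronitrile | CC(C)C#N | starting material
2 | 1,3-dibromopropane | BrCCCBr | starting material
3 | lithiated isobutyronitrile (formed in the flask) | [Li+].C[C-](C)C#N | intermediate
4 | 5-bromo-2,2-dimethylpentanenitrile | N#CC(C)(C)CCCBr | intermediate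
5 | methyl 2-methyl-3-oxopentanoate | CCC(=O)C(C)C(=O)OC | starting material
6 | sodium enolate of 5 (formed in the flask) | CCC([O-])=C(C)C(=O)OC.[Na+] | intermediate
7 | methyl 2-(4-cyano-4-methylpentyl)-2-methyl-3-oxopentanoate (racemic) | CCC(=O)C(C)(CCCC(C)(C)C#N)C(=O)OC | intermediate
8 | 2,2,6-trimethyl-7-oxononanenitrile (racemic) | CCC(=O)C(C)CCCC(C)(C)C#N | intermediate
9 | lithium C7=C8 enolate of 8 (formed in the flask) | [Li+].CC=C([O-])C(C)CCCC(C)(C)C#N | intermediate
10 | 9-(dimethylamino)-2,2,6,8-tetramethyl-7-oxononanenitrile, Mannich base (formed in the flask) | CN(C)CC(C)C(=O)C(C)CCCC(C)(C)C#N | intermediate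
11 | (8-cyano-2,4,8-trimethyl-3-oxononyl)trimethylammonium iodide (formed in the flask) | C[N+](C)(C)CC(C)C(=O)C(C)CCCC(C)(C)C#N.[I-] | intermediate
12 | 2,2,6,8-tetramethyl-7-oxonon-8-enenitrile (racemic) | C=C(C)C(=O)C(C)CCCC(C)(C)C#N | intermediate
13 | 2,2,6,8-tetramethyl-7-[(triisopropylsilyl)oxy]nona-6,8-dienenitrile (C6=C7 isomer mixture) | C=C(C)C(O[Si](C(C)C)(C(C)C)C(C)C)=C(C)CCCC(C)(C)C#N | intermediate
14 | N-(diisobutylaluminio) aldimine of 15 (formed in the flask) | C=C(C)C(O[Si](C(C)C)(C(C)C)C(C)C)=C(C)CCCC(C)(C)C=N[Al](CC(C)C)CC(C)C | intermediate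
15 | 2,2,6,8-tetramethyl-7-[(triisopropylsilyl)oxy]nona-6,8-dienal | C=C(C)C(O[Si](C(C)C)(C(C)C)C(C)C)=C(C)CCCC(C)(C)C=O | intermediate
16 | diethyl {2-[methoxy(methyl)amino]-2-oxoethyl}phosphonate | CCOP(=O)(CC(=O)N(C)OC)OCC | starting material
17 | sodium salt of 16 (formed in the flask) | [Na+].CCOP(=O)(OCC)[CH-]C(=O)N(C)OC | intermediate
18 | (2E)-N-methoxy-N,4,4,8,10-pentamethyl-9-[(triisopropylsilyl)oxy]undeca-2,8,10-trienamide | C=C(C)C(O[Si](C(C)C)(C(C)C)C(C)C)=C(C)CCCC(C)(C)/C=C/C(=O)N(C)OC | intermediate
19 | O-(diisobutylaluminio) hemiaminal of 18 (formed in the flask) | C=C(C)C(O[Si](C(C)C)(C(C)C)C(C)C)=C(C)CCCC(C)(C)/C=C/C(O[Al](CC(C)C)CC(C)C)N(C)OC | intermediate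
20 | (2E)-4,4,8,10-tetramethyl-9-[(triisopropylsilyl)oxy]undeca-2,8,10-trienal | C=C(C)C(O[Si](C(C)C)(C(C)C)C(C)C)=C(C)CCCC(C)(C)/C=C/C=O | intermediate
21 | iminium ion of 20 with the (2S,5S)-imidazolidinone, 2,4-dinitrobenzoate salt (formed in the flask) | C=C(C)C(O[Si](C(C)C)(C(C)C)C(C)C)=C(C)CCCC(C)(C)/C=C/C=[N+]1[C@@H](Cc2ccccc2)C(=O)N(C)[C@H]1C(C)(C)C.[O-]C(=O)c1ccc(cc1[N+](=O)[O-])[N+](=O)[O-] | intermediate
22 | ring-A-closed enamine with O-silylated isopropenyl ketone (C5–C10 bond formed), 2,4-dinitrobenzoate salt (formed in the flask) | C=C(C)C(=[O+][Si](C(C)C)(C(C)C)C(C)C)[C@@]1(C)CCCC(C)(C)[C@@H]1/C=C/N1[C@@H](Cc2ccccc2)C(=O)N(C)[C@H]1C(C)(C)C.[O-]C(=O)c1ccc(cc1[N+](=O)[O-])[N+](=O)[O-] | intermediate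
23 | (1S,4aS,8aS)-3,4a,8,8-tetramethyl-4-[(triisopropylsilyl)oxy]-1,2,4a,5,6,7,8,8a-octahydronaphthalene-1-carbaldehyde | CC1=C(O[Si](C(C)C)(C(C)C)C(C)C)[C@@]2(C)CCCC(C)(C)[C@@H]2[C@@H](C=O)C1 | intermediate
24 | triisopropyl(Dec-oxy)silane | CC1=C(O[Si](C(C)C)(C(C)C)C(C)C)[C@@]2(C)CCCC(C)(C)[C@@H]2CC1 | intermediate
25 | Dec trifluoromethanesulfonate | CC1=C(OS(=O)(=O)C(F)(F)F)[C@@]2(C)CCCC(C)(C)[C@@H]2CC1 | intermediate
26 | but-3-ene-1,2-diol (racemic) | C=CC(O)CO | starting material
27 | 1-(methoxymethoxy)but-3-en-2-ol (racemic) | C=CC(O)COCOC | intermediate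
28 | B-alkyl-9-borabicyclo[3.3.1]nonane from 27, O-borinated (formed in the flask) | COCOCC(OB1C2CCCC1CCC2)CCB1C2CCCC1CCC2 | intermediate
29 | 1-(methoxymethoxy)-4-Dec-butan-2-ol (carbinol epimers) | CC1=C(CCC(O)COCOC)[C@@]2(C)CCCC(C)(C)[C@@H]2CC1 | intermediate
30 | 1-(methoxymethoxy)-4-Dec-butan-2-one | CC1=C(CCC(=O)COCOC)[C@@]2(C)CCCC(C)(C)[C@@H]2CC1 | intermediate
31 | [2-(1,3-dioxolan-2-yl)ethyl]triphenylphosphonium bromide | [Br-].C1COC(CC[P+](c2ccccc2)(c2ccccc2)c2ccccc2)O1 | starting material
32 | [2-(1,3-dioxolan-2-yl)ethylidene]triphenylphosphorane (formed in the flask) | C1COC(CC=P(c2ccccc2)(c2ccccc2)c2ccccc2)O1 | intermediate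
33 | 2-{(2Z)-3-[(methoxymethoxy)methyl]-5-Dec-pent-2-en-1-yl}-1,3-dioxolane | CC1=C(CC/C(=C/CC3OCCO3)COCOC)[C@@]2(C)CCCC(C)(C)[C@@H]2CC1 | intermediate
34 | (3Z)-4-[(methoxymethoxy)methyl]-6-Dec-hex-3-enal | CC1=C(CC/C(=C/CC=O)COCOC)[C@@]2(C)CCCC(C)(C)[C@@H]2CC1 | intermediate
35 | methyl propiolate | C#CC(=O)OC | starting material
36 | methyl 3-(methylzincio)propiolate (formed in the flask) | C[Zn]C#CC(=O)OC | intermediate
37 | methyl (4R,6Z)-4-hydroxy-7-[(methoxymethoxy)methyl]-9-Dec-non-6-en-2-ynoate | CC1=C(CC/C(=C/C[C@@H](O)C#CC(=O)OC)COCOC)[C@@]2(C)CCCC(C)(C)[C@@H]2CC1 | intermediate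
38 | tributyl[(methoxymethoxy)methyl]stannane | CCCC[Sn](CCCC)(CCCC)COCOC | starting material
39 | [(methoxymethoxy)methyl]lithium (formed in the flask) | [Li]COCOC | intermediate
40 | lithium bis[(methoxymethoxy)methyl]cuprate (formed in the flask) | [Li+].COCOC[Cu-]COCOC | intermediate
41 | methyl (2Z,4R,6Z)-4-hydroxy-3,7-bis[(methoxymethoxy)methyl]-9-Dec-nona-2,6-dienoate (formed in the flask) | CC1=C(CC/C(=C/C[C@@H](O)/C(COCOC)=C\C(=O)OC)COCOC)[C@@]2(C)CCCC(C)(C)[C@@H]2CC1 | intermediate
42 | (5R)-4-[(methoxymethoxy)methyl]-5-{(2Z)-3-[(methoxymethoxy)methyl]-5-Dec-pent-2-en-1-yl}furan-2(5H)-one | CC1=C(CC/C(=C/C[C@H]3OC(=O)C=C3COCOC)COCOC)[C@@]2(C)CCCC(C)(C)[C@@H]2CC1 | intermediate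
43 | 16-epi-luffarin L | CC1=C(CC/C(=C/C[C@H]2OC(=O)C=C2CO)CO)[C@@]2(C)CCCC(C)(C)[C@@H]2CC1 | target

**Step count and risks**

Total step count: 19. Longest linear sequence: 18 steps (steps 1–11 and 13–19; step 12 makes the small fragment 27).

Steps most likely to fail:

1. Step 9 (proposed new method). The addition of the tetrasubstituted silyl enol ether to the hindered β-carbon may be slower than protodesilylation by the acid co-catalyst, or the ring-fusion and facial selectivities may be poor. The fallback uses auxiliary control and a stoichiometric Lewis acid, both known chemistry; it sets out from aldehyde 15 and comes back at aldehyde 23. Horner–Wadsworth–Emmons reaction of 15 with diethyl {2-[(4S)-4-benzyl-2-oxo-1,3-oxazolidin-3-yl]-2-oxoethyl}phosphonate (LiCl, i-Pr2NEt, MeCN) would give the (E)-trienimide F1. Me2AlCl (1.4 equiv, CH2Cl2, −30 °C) would promote the auxiliary-controlled intramolecular Diels–Alder (double Michael) reaction through the chelated s-cis imide, whose benzyl group leaves the Si face of the α-carbon open, to give the trans-fused bicyclic imide F2. LiBH4 (THF–MeOH, 0 °C) would cleave the auxiliary to the primary alcohol F3, and Dess–Martin oxidation would return aldehyde 23.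

2. Step 13. Oxidative addition and transmetalation at the tetrasubstituted triflate, flanked by the quaternary C10 and the C8 methyl, may be too slow, so that protodeboronation and β-hydride elimination of the alkylborane take over. The fallback sets out from triflate 25 and comes back at ketone 30. Stille coupling of 25 with tributyl(vinyl)stannane (Pd(PPh3)4, LiCl, THF, reflux), a coupling that tolerates such hindered triflates, would give the 9-vinyl diene F4. Hydroboration of its terminal vinyl group with 9-BBN-H would give the unhindered primary alkylborane F6, which would be coupled (PdCl2(dppf), Cs2CO3, DMF–H2O) with 2-bromo-3-(methoxymethoxy)prop-1-ene F5 (from 2-bromoprop-2-en-1-ol, MOMCl, i-Pr2NEt) to the methylene compound F7. Lemieux–Johnson cleavage (OsO4 cat., NaIO4, 2,6-lutidine, dioxane–H2O), which attacks the unhindered 1,1-disubstituted olefin far faster than the tetrasubstituted ring olefin and the trisubstituted one is absent at this stage, would pass through the diol F8 to ketone 30.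

3. Step 17. Under the basic zinc alkoxide conditions the β,γ-double bond may migrate into conjugation with the aldehyde, the aldehyde may self-condense, or the facial selectivity may be insufficient. The fallback sets the carbinol by reduction instead of addition; it sets out from aldehyde 34 and comes back at ynoate 37. Lithiated methyl propiolate (35, LiN(SiMe3)2, THF, −90 °C) would add rapidly and without stereocontrol to give the C16-epimeric alcohols F9. Buffered Dess–Martin oxidation would give the ynone F10, and Midland reduction with (R)-Alpine-Borane (THF, rt), which reduces alkynyl ketones and especially 4-oxo-2-ynoates to the (R)-propargylic alcohols under neutral conditions, would return 37.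

Further compounds
F1 | step 9 | (4S)-4-benzyl-3-{(2E)-4,4,8,10-tetramethyl-9-[(triisopropylsilyl)oxy]undeca-2,8,10-trienoyl}-1,3-oxazolidin-2-one | C=C(C)C(O[Si](C(C)C)(C(C)C)C(C)C)=C(C)CCCC(C)(C)/C=C/C(=O)N1[C@@H](Cc2ccccc2)COC1=O
F2 | step 9 | (4S)-4-benzyl-3-{[(1S,4aS,8aS)-3,4a,8,8-tetramethyl-4-[(triisopropylsilyl)oxy]-1,2,4a,5,6,7,8,8a-octahydronaphthalen-1-yl]carbonyl}-1,3-oxazolidin-2-one | CC1=C(O[Si](C(C)C)(C(C)C)C(C)C)[C@@]2(C)CCCC(C)(C)[C@@H]2[C@@H](C(=O)N3[C@@H](Cc4ccccc4)COC3=O)C1
F3 | step 9 | {(1S,4aS,8aS)-3,4a,8,8-tetramethyl-4-[(triisopropylsilyl)oxy]-1,2,4a,5,6,7,8,8a-octahydronaphthalen-1-yl}methanol | CC1=C(O[Si](C(C)C)(C(C)C)C(C)C)[C@@]2(C)CCCC(C)(C)[C@@H]2[C@@H](CO)C1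
F4 | step 13 | (4aS,8aS)-1-ethenyl-2,5,5,8a-tetramethyl-3,4,4a,5,6,7,8,8a-octahydronaphthalene | CC1=C(C=C)[C@@]2(C)CCCC(C)(C)[C@@H]2CC1
F5 | step 13 | 2-bromo-3-(methoxymethoxy)prop-1-ene | C=C(Br)COCOC
F6 | step 13 | 9-(2-Dec-ethyl)-9-borabicyclo[3.3.1]nonane | CC1=C(CCB3C4CCCC3CCC4)[C@@]2(C)CCCC(C)(C)[C@@H]2CC1
F7 | step 13 | (4aS,8aS)-1-{3-[(methoxymethoxy)methyl]but-3-en-1-yl}-2,5,5,8a-tetramethyl-3,4,4a,5,6,7,8,8a-octahydronaphthalene | CC1=C(CCC(=C)COCOC)[C@@]2(C)CCCC(C)(C)[C@@H]2CC1
F8 | step 13 | 2-[(methoxymethoxy)methyl]-4-Dec-butane-1,2-diol | CC1=C(CCC(O)(CO)COCOC)[C@@]2(C)CCCC(C)(C)[C@@H]2CC1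
F9 | step 17 | methyl (6Z)-4-hydroxy-7-[(methoxymethoxy)methyl]-9-Dec-non-6-en-2-ynoate (C4 epimers) | CC1=C(CC/C(=C/CC(O)C#CC(=O)OC)COCOC)[C@@]2(C)CCCC(C)(C)[C@@H]2CC1
F10 | step 17 | methyl (6Z)-7-[(methoxymethoxy)methyl]-4-oxo-9-Dec-non-6-en-2-ynoate | CC1=C(CC/C(=C/CC(=O)C#CC(=O)OC)COCOC)[C@@]2(C)CCCC(C)(C)[C@@H]2CC1
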